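**Plan**

- Numbering the chain from the ester carbon C1 to the bromine-bearing C20, the retrosynthesis cuts C10–C11 (sp–sp2) first, then the O–C8 bond of the oxolane, then C8–C9 and C6–C7. The side chain is cut at C17=C18 and C19=C20.
- Enabling feature: C8 is at once a ring carbon of the oxolane (O, C5, C6, C7, C8), an ether carbon and the propargylic carbon of the C9≡C10 alkyne. It can therefore be made planar as the terminal carbon of a copper allenylidene and rebuilt by attack of the C5 oxygen.
- Forward: the C1–C10 chain is assembled from methyl hex-5-enoate (vinyl at C6, ethynyl at C8). The oxolane, the only ring, closes by O–C8 bond formation. The C11–C20 bromo iodo triene, made from hept-6-yn-1-ol, is joined last by Sonogashira coupling.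
- Stereochemistry: C5 (R) comes from hydrolytic kinetic resolution of the terminal epoxide and is not touched again. C8 (S) comes from the ligand-controlled ring closure, in which both C8 epimers converge. The E-alkenes come from syn-hydrozirconation (C11=C12), a stabilised ylide (C17=C18) and Takai olefination (C19=C20).

Key step: step 10

Assumption: the (S,S) antipode of Ph-pybox is taken as the one matched to the (5R) centre for delivery of oxygen to the face of C8 that gives 8S; this sense cannot be derived with certainty for an alkyl-substituted substrate, and if it proves opposite the (R,R) antipode is used with nothing else changed.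

**Route**

Step 1
Reactants: 1 methyl hex-5-enoate
Product: 2 methyl 4-(oxiran-2-yl)butanoate (racemic)
Conditions: mCPBA, CH2Cl2, 0 °C to rt
Reagents that add atoms: mCPBA (3-chloroperoxybenzoic acid), OOC(=O)c1cccc(Cl)c1
Why: Prilezhaev epoxidation of an unhindered terminal alkene with a peracid is dependable and spares the methyl ester, and the racemic outcome is acceptable because the next step resolves it.

Step 2
Reactants: 2 methyl 4-(oxiran-2-yl)butanoate (racemic)
Product: 3 methyl 4-[(2R)-oxiran-2-yl]butanoate
Conditions: (R,R)-(salen)Co(OAc) (0.5 mol %), H2O (0.55 equiv), THF, 0 °C to rt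
Reagents that add atoms: none
Why: Hydrolytic kinetic resolution with the (R,R)-(salen)Co(OAc) complex (trivalent cobalt) is general for terminal alkyl epoxides: the catalyst should hydrate the (S)-epoxide to the diol and leave the (R)-epoxide, so the C5 stereocentre is fixed here by catalyst control, at the price of at most half of the material.

Step 3
Reactants: 3 methyl 4-[(2R)-oxiran-2-yl]butanoate; 4 vinylmagnesium bromide
Product: 5 methyl (5R)-5-hydroxyoct-7-enoate
Conditions: CH2=CHMgBr, CuI (10 mol %), THF, −40 °C; then aq NH4Cl
Reagents that add atoms: vinylmagnesium bromide (4), C=C[Mg]Br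
Why: Copper-catalysed Grignard opening of a terminal epoxide should take place at the unsubstituted carbon C6 faster than the reagent adds to the methyl ester at −40 °C, the C5–O bond is not broken so the R configuration is kept, and the cold quench limits lactonisation of the δ-hydroxy ester.

Step 4
Reactants: 5 methyl (5R)-5-hydroxyoct-7-enoate
Product: 6 methyl (5R)-5-[(tert-butyldimethylsilyl)oxy]oct-7-enoate
Conditions: TBSCl, imidazole, DMF, 0 °C to rt
Reagents that add atoms: tert-butyldimethylsilyl chloride, CC(C)(C)[Si](C)(C)Cl
Why: Silylation of the secondary alcohol with TBSCl and imidazole is routine and removes the hydroxyl that would otherwise lactonise onto C1 or interfere with the oxidation and Grignard steps ahead.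

Step 5
Reactants: 6 methyl (5R)-5-[(tert-butyldimethylsilyl)oxy]oct-7-enoate
Product: 8 methyl (5R)-5-[(tert-butyldimethylsilyl)oxy]-8-hydroxyoctanoate, via alkylborane 7 (not isolated)
Conditions: 9-BBN, THF, 0 °C to rt; then H2O2, aq NaOAc, 0 °C to rt
Reagents that add atoms: hydrogen peroxide, OO
Why: Hydroboration with 9-BBN places boron at the terminal carbon C8 of the monosubstituted alkene with high anti-Markovnikov selectivity and does not reduce esters, and the acetate-buffered peroxide oxidation of the alkylborane (hydroboration–oxidation) spares the methyl ester and the silyl ether.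

Step 6
Reactants: 8 methyl (5R)-5-[(tert-butyldimethylsilyl)oxy]-8-hydroxyoctanoate
Product: 9 methyl (5R)-5-[(tert-butyldimethylsilyl)oxy]-8-oxooctanoate
Conditions: Dess–Martin periodinane, CH2Cl2, 0 °C to rt
Reagents that add atoms: none
Why: Dess–Martin oxidation converts the primary alcohol into the aldehyde under near-neutral conditions without overoxidation, and C5 carries no acidic hydrogen next to the new carbonyl, so its configuration is not at risk.

Step 7
Reactants: 9 methyl (5R)-5-[(tert-butyldimethylsilyl)oxy]-8-oxooctanoate; 10 ethynylmagnesium bromide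
Product: 11 methyl (5R)-5-[(tert-butyldimethylsilyl)oxy]-8-hydroxydec-9-ynoate (both C8 epimers)
Conditions: HC≡CMgBr, THF, −78 to −20 °C; then aq NH4Cl
Reagents that add atoms: ethynylmagnesium bromide (10), C#C[Mg]Br
Why: Addition of the ethynyl Grignard reagent to an aldehyde is fast at low temperature while the methyl ester is left alone, and the lack of facial control at C8 is of no consequence because the key step erases this centre.

Step 8
Reactants: 11 methyl (5R)-5-[(tert-butyldimethylsilyl)oxy]-8-hydroxydec-9-ynoate (both C8 epimers)
Product: 12 methyl (5R)-5-[(tert-butyldimethylsilyl)oxy]-8-[(2,3,4,5,6-pentafluorobenzoyl)oxy]dec-9-ynoate (both C8 epimers)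
Conditions: C6F5COCl, Et3N, DMAP (cat.), CH2Cl2, 0 °C
Reagents that add atoms: pentafluorobenzoyl chloride, O=C(Cl)c1c(F)c(F)c(F)c(F)c1F
Why: Acylation of the secondary propargylic alcohol with an acid chloride under amine/DMAP catalysis is standard, and the electron-poor pentafluorobenzoate is installed as the leaving group that an alkyl-substituted propargylic position needs for ionisation.

Step 9
Reactants: 12 methyl (5R)-5-[(tert-butyldimethylsilyl)oxy]-8-[(2,3,4,5,6-pentafluorobenzoyl)oxy]dec-9-ynoate (both C8 epimers)
Product: 13 methyl (5R)-5-hydroxy-8-[(2,3,4,5,6-pentafluorobenzoyl)oxy]dec-9-ynoate (both C8 epimers)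
Conditions: HF·pyridine, pyridine, THF, 0 °C to rt
Reagents that add atoms: none
Why: Fluoride-mediated cleavage of a secondary TBS ether with pyridine-buffered HF·pyridine is a standard desilylation that should leave the activated ester, the terminal alkyne and the methyl ester intact, and the free δ-hydroxy ester is taken into the next step without storage to limit lactonisation.

Step 10
Reactants: 13 methyl (5R)-5-hydroxy-8-[(2,3,4,5,6-pentafluorobenzoyl)oxy]dec-9-ynoate (both C8 epimers)
Product: 14 methyl 4-[(2R,5S)-5-ethynyloxolan-2-yl]butanoate
Conditions: (CuOTf)2·C6H6 (5 mol % Cu), (S,S)-Ph-pybox (6 mol %), iPr2NEt (1.2 equiv), CF3CH2OH (0.02 M), −10 °C, Ar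
Reagents that add atoms: none
Why: Proposed new method: monovalent copper bound to (S,S)-Ph-pybox (2,6-bis[(4S)-4-phenyl-4,5-dihydro-1,3-oxazol-2-yl]pyridine) should coordinate the terminal alkyne, iPr2NEt should give the copper acetylide, and loss of pentafluorobenzoate from C8 should give a copper allenylidene (Cu=C10=C9=C8) in which C8 is trigonal, so that both C8 epimers of 13 feed one intermediate; the C5 hydroxyl then adds to C8 and protonolysis of the resulting acetylide releases 14 and the catalyst. The closest known reaction type is copper/pybox-catalysed enantioselective propargylic substitution of terminal propargylic esters through copper allenylidenes, established for intermolecular etherification with alcohols and for intramolecular amination, mostly on aryl-substituted esters. The oxolane closes in a 5-exo mode, the oxygen attacking the trigonal C8 while the C8=C9 bond stays outside the ring. The new C8 stereocentre is set by the ligand, whose antipode is chosen to match the fixed (5R) centre so that oxygen reaches the face of C8 that places the ethynyl group trans to the C5 side chain (8S). The step needs attack at C8 and not at C10, ring closure ahead of solvent capture or lactonisation onto C1, and ionisation of an alkyl-substituted ester; these are secured by the terminal alkyne, the 1,4-placement of hydroxyl and leaving group at high dilution, a weakly nucleophilic ionising solvent with only a tertiary amine as base at low temperature, and the electron-poor pentafluorobenzoate.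

Step 11
Reactants: 15 hept-6-yn-1-ol
Product: 17 (6E)-7-iodohept-6-en-1-ol, via zirconated alkenyl alkoxide 16 (not isolated)
Conditions: Cp2Zr(H)Cl (2.3 equiv), THF, rt; then I2, 0 °C
Reagents that add atoms: iodine, II
Why: Hydrozirconation of a terminal alkyne with Cp2Zr(H)Cl (tetravalent zirconium) is a syn addition that puts zirconium on the terminal carbon, the first equivalent being consumed by the hydroxyl as its zirconium alkoxide, and iodinolysis of the alkenyl–zirconium bond proceeds with retention, which fixes the E geometry of the future C11=C12 bond.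

Step 12
Reactants: 17 (6E)-7-iodohept-6-en-1-ol
Product: 18 (6E)-7-iodohept-6-enal
Conditions: Dess–Martin periodinane, CH2Cl2, 0 °C to rt
Reagents that add atoms: none
Why: Dess–Martin oxidation of the primary alcohol is compatible with the alkenyl iodide and stops at the aldehyde.

Step 13
Reactants: 18 (6E)-7-iodohept-6-enal; 19 (triphenylphosphoranylidene)acetaldehyde
Product: 20 (2E,8E)-9-iodonona-2,8-dienal
Conditions: Ph3P=CHCHO, toluene, 80 °C
Reagents that add atoms: (triphenylphosphoranylidene)acetaldehyde (19), O=CC=P(c1ccccc1)(c1ccccc1)c1ccccc1
Why: Wittig olefination with the stabilised formylmethylene ylide is strongly E-selective with aliphatic aldehydes, and the conjugated aldehyde formed reacts with the ylide more slowly than the saturated one, so homologation should stop at the (2E)-enal that carries the future C17=C18 bond.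

Step 14
Reactants: 20 (2E,8E)-9-iodonona-2,8-dienal; 21 bromoform
Product: 22 (1E,7E,9E)-10-bromo-1-iododeca-1,7,9-triene
Conditions: CHBr3, CrBr2, THF, 0 °C to rt, dark
Reagents that add atoms: bromoform (21), BrC(Br)Br
Why: Takai olefination, in which a geminal dichromium species from bromoform and CrBr2 (divalent chromium) adds to the aldehyde and eliminates, gives (E)-alkenyl bromides preferentially, CrBr2 in place of CrCl2 avoids bromine–chlorine exchange, and without nickel the alkenyl iodide is inert to divalent chromium.

Step 15
Reactants: 14 methyl 4-[(2R,5S)-5-ethynyloxolan-2-yl]butanoate; 22 (1E,7E,9E)-10-bromo-1-iododeca-1,7,9-triene (1.2 equiv)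
Product: 23 methyl 4-[(2R,5S)-5-[(3E,9E,11E)-12-bromododeca-3,9,11-trien-1-yn-1-yl]oxolan-2-yl]butanoate
Conditions: Pd(PPh3)4 (5 mol %), CuI (10 mol %), Et3N, THF, 0 °C to rt, degassed, dark
Reagents that add atoms: none
Why: Sonogashira coupling with Pd(PPh3)4 (zerovalent palladium) and CuI engages the alkenyl C–I bond much faster than the dienyl C–Br bond at or below room temperature, proceeds with retention of alkene geometry, and touches neither the ester nor the two oxolane stereocentres, so the last C10–C11 bond should form without disturbing the bromodiene.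

**Compound list**

1 | methyl hex-5-enoate | C=CCCCC(=O)OC | starting material
2 | methyl 4-(oxiran-2-yl)butanoate (racemic) | COC(=O)CCCC1CO1 | intermediate
3 | methyl 4-[(2R)-oxiran-2-yl]butanoate | COC(=O)CCC[C@@H]1CO1 | intermediate
4 | vinylmagnesium bromide | C=C[Mg]Br | starting material
5 | methyl (5R)-5-hydroxyoct-7-enoate | COC(=O)CCC[C@@H](O)CC=C | intermediate
6 | methyl (5R)-5-[(tert-butyldimethylsilyl)oxy]oct-7-enoate | COC(=O)CCC[C@@H](O[Si](C)(C)C(C)(C)C)CC=C | intermediate
7 | methyl (5S)-8-(9-borabicyclo[3.3.1]nonan-9-yl)-5-[(tert-butyldimethylsilyl)oxy]octanoate (not isolated; the descriptor changes by the priority rules only, the spatial arrangement at C5 is that of 6) | COC(=O)CCC[C@@H](O[Si](C)(C)C(C)(C)C)CCCB1C2CCCC1CCC2 | intermediate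
8 | methyl (5R)-5-[(tert-butyldimethylsilyl)oxy]-8-hydroxyoctanoate | COC(=O)CCC[C@@H](O[Si](C)(C)C(C)(C)C)CCCO | intermediate
9 | methyl (5R)-5-[(tert-butyldimethylsilyl)oxy]-8-oxooctanoate | COC(=O)CCC[C@@H](O[Si](C)(C)C(C)(C)C)CCC=O | intermediate
10 | ethynylmagnesium bromide | C#C[Mg]Br | starting material
11 | methyl (5R)-5-[(tert-butyldimethylsilyl)oxy]-8-hydroxydec-9-ynoate (both C8 epimers) | COC(=O)CCC[C@@H](O[Si](C)(C)C(C)(C)C)CCC(O)C#C | intermediate
12 | methyl (5R)-5-[(tert-butyldimethylsilyl)oxy]-8-[(2,3,4,5,6-pentafluorobenzoyl)oxy]dec-9-ynoate (both C8 epimers) | COC(=O)CCC[C@@H](O[Si](C)(C)C(C)(C)C)CCC(OC(=O)c1c(F)c(F)c(F)c(F)c1F)C#C | intermediate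
13 | methyl (5R)-5-hydroxy-8-[(2,3,4,5,6-pentafluorobenzoyl)oxy]dec-9-ynoate (both C8 epimers) | COC(=O)CCC[C@@H](O)CCC(OC(=O)c1c(F)c(F)c(F)c(F)c1F)C#C | intermediate
14 | methyl 4-[(2R,5S)-5-ethynyloxolan-2-yl]butanoate | COC(=O)CCC[C@@H]1CC[C@@H](C#C)O1 | intermediate
15 | hept-6-yn-1-ol | C#CCCCCCO | starting material
16 | chlorobis(cyclopentadienyl)zirconium (6E)-7-[chlorobis(cyclopentadienyl)zirconio]hept-6-en-1-olate (not isolated) | Cl[Zr+2]OCCCCC/C=C/[Zr+2]Cl.c1cc[cH-]c1.c1cc[cH-]c1.c1cc[cH-]c1.c1cc[cH-]c1 | intermediate
17 | (6E)-7-iodohept-6-en-1-ol | OCCCCC/C=C/I | intermediate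
18 | (6E)-7-iodohept-6-enal | O=CCCCC/C=C/I | intermediate
19 | (triphenylphosphoranylidene)acetaldehyde | O=CC=P(c1ccccc1)(c1ccccc1)c1ccccc1 | starting material
20 | (2E,8E)-9-iodonona-2,8-dienal | O=C/C=C/CCCC/C=C/I | intermediate
21 | bromoform | BrC(Br)Br | starting material
22 | (1E,7E,9E)-10-bromo-1-iododeca-1,7,9-triene | I/C=C/CCCC/C=C/C=C/Br | intermediate
23 | methyl 4-[(2R,5S)-5-[(3E,9E,11E)-12-bromododeca-3,9,11-trien-1-yn-1-yl]oxolan-2-yl]butanoate | COC(=O)CCC[C@@H]1CC[C@@H](C#C/C=C/CCCC/C=C/C=C/Br)O1 | target

**Step count**

Total steps: 15. Longest linear sequence: 11 (steps 1 to 10, then step 15); the side-chain fragment takes steps 11 to 14.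

**Steps most likely to fail, with fallbacks**

1. Step 10. The alkyl-substituted propargylic ester may ionise too slowly for the copper acetylide to expel pentafluorobenzoate. The hydroxyl may also reach C8 with poor facial selectivity, or lactonisation onto C1 may outrun ring closure. The fallback replaces the stereoconvergent substitution by a stereospecific one built from known reactions; it sets out from 11 and returns at 14.
   - Dess–Martin oxidation of 11 would give the ynone methyl (5R)-5-[(tert-butyldimethylsilyl)oxy]-8-oxodec-9-ynoate F1.
   - Midland reduction with (R)-Alpine-Borane, the reagent that reduces oct-1-yn-3-one to the (R)-carbinol, should give methyl (5R,8R)-5-[(tert-butyldimethylsilyl)oxy]-8-hydroxydec-9-ynoate F2 under reagent control.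
   - MsCl and Et3N in CH2Cl2 at −20 °C would give methyl (5R,8R)-5-[(tert-butyldimethylsilyl)oxy]-8-[(methanesulfonyl)oxy]dec-9-ynoate F3.
   - HF·pyridine would free the C5 hydroxyl to give methyl (5R,8R)-5-hydroxy-8-[(methanesulfonyl)oxy]dec-9-ynoate F4.
   - On warming with 2,6-lutidine in MeCN, this should close by intramolecular SN2 displacement (5-exo-tet) with inversion at C8, giving 14.

2. Step 15. Oxidative addition of zerovalent palladium into the dienyl C20–Br bond may compete with that into the C11–I bond, leading to double coupling and oligomers, with oxidative alkyne homocoupling as a further drain. The fallback introduces bromine only after the coupling; it sets out from 14 and 20 and returns at 23.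
   - Sonogashira coupling of 14 with the iodo dienal 20, which carries a single halogen (Pd(PPh3)4, CuI, Et3N, THF), would give methyl 4-[(2R,5S)-5-[(3E,9E)-11-oxoundeca-3,9-dien-1-yn-1-yl]oxolan-2-yl]butanoate F5.
   - Takai bromo-olefination of this aldehyde (CHBr3, CrBr2, THF) would then install C20 and its bromine as the last operation, conditions that an ester, an oxolane and an enyne tolerate, giving 23.

3. Step 14. The chromium olefination may give incomplete E-selectivity at the new C19=C20 bond and lose aldehyde to reductive side reactions, leaving geometric isomers that are hard to remove at the triene stage. The fallback builds the bromodiene stereospecifically by cross-coupling; it sets out from 15 and returns at 22.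
   - Hydrozirconation of 15 as in step 11 gives 16. Instead of iodinolysis, Pd(PPh3)4-catalysed coupling of this alkenylzirconium species with (E)-1-bromo-2-iodoethene at its C–I bond (Negishi-type coupling, retention at both alkenes) should give (6E,8E)-9-bromonona-6,8-dien-1-ol F6.
   - Dess–Martin oxidation would give (6E,8E)-9-bromonona-6,8-dienal F7.
   - Takai iodo-olefination (CHI3, CrCl2, THF/1,4-dioxane), the classical use of that reaction on a saturated aldehyde and free of halogen exchange, would give 22.

Further compounds
F1 | step 10 | methyl (5R)-5-[(tert-butyldimethylsilyl)oxy]-8-oxodec-9-ynoate | COC(=O)CCC[C@@H](O[Si](C)(C)C(C)(C)C)CCC(=O)C#C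
F2 | step 10 | methyl (5R,8R)-5-[(tert-butyldimethylsilyl)oxy]-8-hydroxydec-9-ynoate | COC(=O)CCC[C@@H](O[Si](C)(C)C(C)(C)C)CC[C@@H](O)C#C
F3 | step 10 | methyl (5R,8R)-5-[(tert-butyldimethylsilyl)oxy]-8-[(methanesulfonyl)oxy]dec-9-ynoate | COC(=O)CCC[C@@H](O[Si](C)(C)C(C)(C)C)CC[C@@H](OS(C)(=O)=O)C#C
F4 | step 10 | methyl (5R,8R)-5-hydroxy-8-[(methanesulfonyl)oxy]dec-9-ynoate | COC(=O)CCC[C@@H](O)CC[C@@H](OS(C)(=O)=O)C#C
F5 | step 15 | methyl 4-[(2R,5S)-5-[(3E,9E)-11-oxoundeca-3,9-dien-1-yn-1-yl]oxolan-2-yl]butanoate | COC(=O)CCC[C@@H]1CC[C@@H](C#C/C=C/CCCC/C=C/C=O)O1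
F6 | step 14 | (6E,8E)-9-bromonona-6,8-dien-1-ol | OCCCCC/C=C/C=C/Br
F7 | step 14 | (6E,8E)-9-bromonona-6,8-dienal | O=CCCCC/C=C/C=C/Br
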